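**Strategy.** Atoms carry labdane numbers (see remark). Ring B is closed last, inside a temporary cyclohexanone "ring X" (C2, C1, C10, C5, C6, C7) that is easier to build. An organocatalytic Robinson annulation sets C5 and two conjugate additions set quaternary C10, which then bears the C9–C8 ester arm. The key step, a transannular Claisen condensation of the C7 ketone enolate onto the C8 ester, forms C7–C8 and closes ring B as a bicyclo[2.2.2]octane-2,6-dione. It exploits the two acetic-type arms on C10 (C1–C2 and C9–C8). Hydroxide then cuts C2–C7, freeing the C2 acid and leaving the ring B ketone at C8. Linalool supplies C11–C16, and ring C closes by alkoxymercuration.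

Key step: step 11

Remark (numbering): C8 is the ring-fusion carbon bearing CH3 (C17) and the ether oxygen, C7 the ring CH2 next to it, C9 the ring-fusion CH. C10 is the quaternary carbon bearing CH3 (C20) and CH2CO2H (C1, C2). C5 is the CH bearing C(CH3)2CO2CH3 (C4, C3). C11–C12 lead to C13 (CH3 C16, vinyl C14–C15).

Assumption: (R)-(−)-linalool of high enantiomeric purity is taken as commercially available.

Step 1
Reactants: 1 methyl 2-methylpropanoate; 2 3-bromoprop-1-ene
Product: 3 methyl 2,2-dimethylpent-4-enoate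
Conditions: LiN(iPr)2, THF, −78 °C; then 2, −78 to 0 °C
Reagents that add atoms: none
Why: Alkylation of the tertiary ester enolate with allyl bromide (SN2) is routine and builds quaternary C4.

Step 2
Reactants: 3 methyl 2,2-dimethylpent-4-enoate
Product: 4 methyl 2,2-dimethyl-4-oxobutanoate
Conditions: O3, CH2Cl2, −78 °C; then Me2S, −78 °C to rt
Reagents that add atoms: ozone, O=[O+][O-]
Why: Ozonolysis with reductive work-up cleaves the terminal alkene to the aldehyde (the future C10) and leaves the hindered ester alone.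

Step 3
Reactants: 4 methyl 2,2-dimethyl-4-oxobutanoate; 5 but-3-en-2-one
Product: 7 methyl 2-methyl-2-[(1S)-4-oxocyclohex-2-en-1-yl]propanoate, via keto aldehyde 6 (not isolated)
Conditions: (R)-2-[methoxy(diphenyl)methyl]pyrrolidine (5 mol%), ethyl 3,4-dihydroxybenzoate (20 mol%), neat, 4 °C; then LiOH (0.2 equiv), i-PrOH, 0 °C to rt
Reagents that add atoms: none
Why: Enamine-catalysed asymmetric Michael addition of the aldehyde to the vinyl ketone sets C5 (the (R)-catalyst shields one enamine face, so (3R)-6 should form, by the usual model for diarylprolinol ethers), and intramolecular aldol condensation (Robinson annulation) then closes ring X faster than the aldehyde can epimerise.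

Step 4
Reactants: 7 methyl 2-methyl-2-[(1S)-4-oxocyclohex-2-en-1-yl]propanoate; 8 tert-butyl[(1-methoxyethenyl)oxy]dimethylsilane
Product: 9 methyl 2-[(1S,2R)-4-{[tert-butyl(dimethyl)silyl]oxy}-2-(2-methoxy-2-oxoethyl)cyclohex-3-en-1-yl]-2-methylpropanoate
Conditions: Tf2NH (2 mol%), CH2Cl2, −78 °C
Reagents that add atoms: none
Why: Mukaiyama–Michael addition places the acetate arm (C9–C8) on the β-carbon C10 anti to the bulky C5 substituent and transfers silicon to oxygen, giving the regiodefined enol ether; this C10 centre is temporary.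

Step 5
Reactants: 9 the silyl enol ether from step 4
Product: 10 methyl 2-[(1S)-2-(2-methoxy-2-oxoethyl)-4-oxocyclohex-2-en-1-yl]-2-methylpropanoate
Conditions: Pd(OAc)2 (1.05 equiv), MeCN, 40 °C
Reagents that add atoms: none
Why: Saegusa–Ito oxidation (palladium enolate, then β-hydride elimination of the C10 hydrogen) restores the C1=C10 enone, now with the acetate arm on C10.

Step 6
Reactants: 10 the 3-substituted enone from step 5
Product: 11 methyl 2-[(1S,2S)-2-(2-methoxy-2-oxoethyl)-2-methyl-4-(trimethylsilyloxy)cyclohex-3-en-1-yl]-2-methylpropanoate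
Conditions: CuI, MeLi (2 equiv), THF, 0 °C; then Me3SiCl, 10, −78 to −40 °C; Et3N quench
Reagents that add atoms: lithium dimethylcuprate, [Li+].C[Cu-]C; chlorotrimethylsilane, C[Si](C)(C)Cl
Why: Silyl-chloride-accelerated cuprate conjugate addition should deliver methyl (C20) to C10 anti to the C5 substituent, so the quaternary centre forms with methyl trans and the ester arm cis to that substituent, and the enolate is trapped as a silyl enol ether that masks the ketone for step 10.

Step 7
Reactants: 12 (R)-(−)-linalool, (3R)-3,7-dimethylocta-1,6-dien-3-ol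
Product: 13 triethyl{[(3R)-3,7-dimethylocta-1,6-dien-3-yl]oxy}silane
Conditions: Et3SiOTf, 2,6-lutidine, CH2Cl2, −78 to 0 °C
Reagents that add atoms: triethylsilyl trifluoromethanesulfonate, CC[Si](CC)(CC)OS(=O)(=O)C(F)(F)F
Why: Silyl triflate silylation protects the hindered tertiary C13 alcohol without touching the stereocentre.

Step 8
Reactants: 13 the silyl ether of linalool
Product: 14 (3R)-3-methyl-3-(triethylsilyloxy)pent-4-en-1-ol
Conditions: O3, CH2Cl2/MeOH, pyridine, −78 °C (Sudan Red 7B end point); then NaBH4, −78 to 0 °C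
Reagents that add atoms: ozone, O=[O+][O-]
Why: Ozone attacks the electron-rich trisubstituted alkene much faster than the hindered vinyl group, and borohydride work-up reduces the ozonide to the primary alcohol (C11).

Step 9
Reactants: 14 (3R)-3-methyl-3-(triethylsilyloxy)pent-4-en-1-ol
Product: 15 triethyl{[(3R)-5-iodo-3-methylpent-1-en-3-yl]oxy}silane
Conditions: I2, PPh3, imidazole, CH2Cl2, 0 °C
Reagents that add atoms: iodine, II
Why: Appel-type iodination converts the primary alcohol into the iodide by SN2 displacement of the oxyphosphonium group.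

Step 10
Reactants: 11 the silyl enol ether from step 6; 15 the iodide from step 9
Product: 17 methyl (5R)-2-[(1R,2S)-2-(1-methoxy-2-methyl-1-oxopropan-2-yl)-1-methyl-5-oxocyclohexyl]-5-methyl-5-(triethylsilyloxy)hept-6-enoate (both C2 epimers), via alkylated silyl enol ether 16 (not isolated)
Conditions: LiN(iPr)2 (1.1 equiv), THF, −78 °C; then 15, DMPU, −78 to −30 °C; then K2CO3 (cat.), MeOH, 0 °C
Reagents that add atoms: none
Why: With the ketone masked and the other ester lacking α-hydrogens, the base can only deprotonate C9, the ester enolate is alkylated by the primary iodide (SN2) at low temperature, and mild methanolysis frees the ketone; C9 forms as an epimer mixture that is corrected in step 12.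

Step 11
Reactants: 17 the ring X keto diester from step 10
Product: 18 methyl 2-methyl-2-{(1R,4R,8S)-4-methyl-3-[(3R)-3-methyl-3-(triethylsilyloxy)pent-4-en-1-yl]-2,6-dioxobicyclo[2.2.2]octan-8-yl}propanoate (both C3 epimers)
Conditions: LiN(iPr)2 (2.2 equiv), THF, −78 to −10 °C; AcOH quench at −78 °C
Reagents that add atoms: none
Why: The base removes a proton from C7, the unhindered α′-carbon of the C2 ketone (C1 is neopentyl, C9–H is a hindered tertiary ester hydrogen), and on warming the C7 enolate adds to the C8 ester carbonyl on the axial arm of C10 and expels methoxide (intramolecular Claisen condensation). The closest known reaction is the internal Claisen condensation of 3-substituted cyclohexanones with an ester two atoms from the ring, which gives bicyclo[2.2.2]octane-2,6-diones. Ring B (C5–C6–C7–C8–C9–C10) closes in a 6-(enolexo)-exo-trig mode through a boat form of ring X. The only new stereocentre is bridgehead C7, whose configuration is fixed by the bicyclic framework and which becomes CH2 again in step 12. The step needs chemoselectivity for the C8 ester over the C3 ester, which should hold because C3 is α-quaternary and could only be reached with the bulky C5 substituent axial; the second equivalent of base converts 18 into its enolate, which the liberated lithium methoxide cannot cleave.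

Step 12
Reactants: 18 the bicyclic diketone from step 11
Product: 19 2-{(1R,2S,6S)-6-(1-methoxy-2-methyl-1-oxopropan-2-yl)-1-methyl-2-[(3R)-3-methyl-3-(triethylsilyloxy)pent-4-en-1-yl]-3-oxocyclohexyl}acetic acid
Conditions: LiOH, THF/H2O, 0 °C to rt; then dilute HCl to pH 4, 0 °C
Reagents that add atoms: lithium hydroxide, [Li+].[OH-]
Why: Retro-Claisen cleavage of the non-enolisable β-diketone: hydroxide should add to the less hindered C2 carbonyl (flanked by CH2, remote from the C5 group and the C9 side chain) and break C2–C7 to the C8 ketone enolate, which opens ring X, frees the C2 acid beside the untouched hindered methyl ester, and lets C9 settle as the equatorial epimer (H trans to the C10 methyl).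

Step 13
Reactants: 19 the ring B keto acid from step 12
Product: 20 2-{(1S,2R,6S)-6-(1-methoxy-2-methyl-1-oxopropan-2-yl)-1-methyl-3-methylidene-2-[(3R)-3-methyl-3-(triethylsilyloxy)pent-4-en-1-yl]cyclohexyl}acetic acid
Conditions: Ph3PCH3Br, KOtBu (3 equiv each), THF, 0 to 60 °C
Reagents that add atoms: methylenetriphenylphosphorane, C=P(c1ccccc1)(c1ccccc1)c1ccccc1
Why: Wittig methylenation turns the hindered C8 ketone into the exocyclic C8=C17 alkene, the carboxylate being inert to the ylide and C9 keeping its equatorial side chain.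

Step 14
Reactants: 20 the methylidene acid from step 13
Product: 21 2-{(1S,2R,6S)-2-[(3R)-3-hydroxy-3-methylpent-4-en-1-yl]-6-(1-methoxy-2-methyl-1-oxopropan-2-yl)-1-methyl-3-methylidenecyclohexyl}acetic acid
Conditions: Bu4NF, AcOH, THF, 0 °C to rt
Reagents that add atoms: none
Why: Buffered fluoride cleaves the Si–O bond and frees the tertiary C13 alcohol without acid strong enough to ionise the allylic position.

Step 15
Reactants: 21 the hydroxy alkene acid from step 14
Product: 23 2-[(2R,4aS,5R,6S,8aS)-2-ethenyl-6-(1-methoxy-2-methyl-1-oxopropan-2-yl)-2,5,8a-trimethyloctahydro-2H-chromen-5-yl]acetic acid (target), via organomercurial 22 (not isolated)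
Conditions: Hg(OAc)2 (1.05 equiv), THF, 0 °C; then NaBH4, aq. NaOH, 0 °C; acidify to pH 4
Reagents that add atoms: none
Why: Intramolecular alkoxymercuration–demercuration: Markovnikov 6-exo attack of the C13 hydroxyl on the mercurinium ion at C8 from the face trans to the axial C10 methyl should give the trans-fused pyran and set C8, borohydride then turns CH2Hg into the C17 methyl, C13 is never ionised, and the equatorial CH2CO2H arm cannot reach C8.

**Compound list**

1 | methyl 2-methylpropanoate (methyl isobutyrate) | COC(=O)C(C)C | starting material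
2 | 3-bromoprop-1-ene (allyl bromide) | C=CCBr | starting material
3 | methyl 2,2-dimethylpent-4-enoate | COC(=O)C(C)(C)CC=C | intermediate
4 | methyl 2,2-dimethyl-4-oxobutanoate | COC(=O)C(C)(C)CC=O | intermediate
5 | but-3-en-2-one (methyl vinyl ketone) | CC(=O)C=C | starting material
6 | methyl (3R)-3-formyl-2,2-dimethyl-6-oxoheptanoate | COC(=O)C(C)(C)[C@H](C=O)CCC(C)=O | intermediate (not isolated)
7 | methyl 2-methyl-2-[(1S)-4-oxocyclohex-2-en-1-yl]propanoate | O=C1C=C[C@@H](C(C)(C)C(=O)OC)CC1 | intermediate
8 | tert-butyl[(1-methoxyethenyl)oxy]dimethylsilane | C=C(OC)O[Si](C)(C)C(C)(C)C | starting material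
9 | methyl 2-[(1S,2R)-4-{[tert-butyl(dimethyl)silyl]oxy}-2-(2-methoxy-2-oxoethyl)cyclohex-3-en-1-yl]-2-methylpropanoate | CC(C)(C)[Si](C)(C)OC1=C[C@H](CC(=O)OC)[C@@H](C(C)(C)C(=O)OC)CC1 | intermediate
10 | methyl 2-[(1S)-2-(2-methoxy-2-oxoethyl)-4-oxocyclohex-2-en-1-yl]-2-methylpropanoate | O=C1C=C(CC(=O)OC)[C@@H](C(C)(C)C(=O)OC)CC1 | intermediate
11 | methyl 2-[(1S,2S)-2-(2-methoxy-2-oxoethyl)-2-methyl-4-(trimethylsilyloxy)cyclohex-3-en-1-yl]-2-methylpropanoate | C[Si](C)(C)OC1=C[C@@](C)(CC(=O)OC)[C@@H](C(C)(C)C(=O)OC)CC1 | intermediate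
12 | (R)-(−)-linalool, (3R)-3,7-dimethylocta-1,6-dien-3-ol | CC(C)=CCC[C@@](C)(O)C=C | starting material
13 | triethyl{[(3R)-3,7-dimethylocta-1,6-dien-3-yl]oxy}silane | CC(C)=CCC[C@@](C)(O[Si](CC)(CC)CC)C=C | intermediate
14 | (3R)-3-methyl-3-(triethylsilyloxy)pent-4-en-1-ol | OCC[C@@](C)(O[Si](CC)(CC)CC)C=C | intermediate
15 | triethyl{[(3R)-5-iodo-3-methylpent-1-en-3-yl]oxy}silane | ICC[C@@](C)(O[Si](CC)(CC)CC)C=C | intermediate
16 | C9-alkylated trimethylsilyl enol ether (silyl enol ether of 17, C2=C1) | C[Si](C)(C)OC1=C[C@@](C)(C(CC[C@@](C)(O[Si](CC)(CC)CC)C=C)C(=O)OC)[C@@H](C(C)(C)C(=O)OC)CC1 | intermediate (not isolated)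
17 | methyl (5R)-2-[(1R,2S)-2-(1-methoxy-2-methyl-1-oxopropan-2-yl)-1-methyl-5-oxocyclohexyl]-5-methyl-5-(triethylsilyloxy)hept-6-enoate (both C2 epimers) | O=C1C[C@@](C)(C(CC[C@@](C)(O[Si](CC)(CC)CC)C=C)C(=O)OC)[C@@H](C(C)(C)C(=O)OC)CC1 | intermediate
18 | methyl 2-methyl-2-{(1R,4R,8S)-4-methyl-3-[(3R)-3-methyl-3-(triethylsilyloxy)pent-4-en-1-yl]-2,6-dioxobicyclo[2.2.2]octan-8-yl}propanoate (both C3 epimers) | O=C1C[C@@]2(C)C(CC[C@@](C)(O[Si](CC)(CC)CC)C=C)C(=O)[C@@H]1C[C@@H]2C(C)(C)C(=O)OC | intermediate
19 | 2-{(1R,2S,6S)-6-(1-methoxy-2-methyl-1-oxopropan-2-yl)-1-methyl-2-[(3R)-3-methyl-3-(triethylsilyloxy)pent-4-en-1-yl]-3-oxocyclohexyl}acetic acid | O=C1CC[C@H](C(C)(C)C(=O)OC)[C@@](C)(CC(=O)O)[C@@H]1CC[C@@](C)(O[Si](CC)(CC)CC)C=C | intermediate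
20 | 2-{(1S,2R,6S)-6-(1-methoxy-2-methyl-1-oxopropan-2-yl)-1-methyl-3-methylidene-2-[(3R)-3-methyl-3-(triethylsilyloxy)pent-4-en-1-yl]cyclohexyl}acetic acid | C=C1CC[C@H](C(C)(C)C(=O)OC)[C@@](C)(CC(=O)O)[C@@H]1CC[C@@](C)(O[Si](CC)(CC)CC)C=C | intermediate
21 | 2-{(1S,2R,6S)-2-[(3R)-3-hydroxy-3-methylpent-4-en-1-yl]-6-(1-methoxy-2-methyl-1-oxopropan-2-yl)-1-methyl-3-methylidenecyclohexyl}acetic acid | C=C1CC[C@H](C(C)(C)C(=O)OC)[C@@](C)(CC(=O)O)[C@@H]1CC[C@@](C)(O)C=C | intermediate
22 | C17 acetoxymercurio derivative of the target (CH2HgOAc on C8) | C=C[C@@]1(C)CC[C@H]2[C@](C)(CC(=O)O)[C@@H](C(C)(C)C(=O)OC)CC[C@]2(C[Hg]OC(C)=O)O1 | intermediate (not isolated)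
23 | 2-[(2R,4aS,5R,6S,8aS)-2-ethenyl-6-(1-methoxy-2-methyl-1-oxopropan-2-yl)-2,5,8a-trimethyloctahydro-2H-chromen-5-yl]acetic acid | C=C[C@@]1(C)CC[C@H]2[C@](C)(CC(=O)O)[C@@H](C(C)(C)C(=O)OC)CC[C@]2(C)O1 | target

**Count.** Total steps: 15. Longest linear sequence: 12 (steps 1–6 and 10–15); steps 7–9 make the side-chain iodide.

**Steps most likely to fail**

Step 11. Proton transfer may occur at C9 or C1 instead of C7, an ester enolate may then attack the C3 ester in a Dieckmann-type closure, or methoxide may reverse the condensation before the diketone is protected as its enolate. The fallback sets out from 17 and returns at 18. Me3SnOH (1,2-dichloroethane, 80 °C) should cleave the C8 methyl ester, whose carbonyl is less shielded than the α-quaternary C3 ester, to the carboxylic acid F1. DCC and pentafluorophenol convert it into the pentafluorophenyl ester F2. Soft enolisation of the ketone with MgBr2·OEt2 and i-Pr2NEt in CH2Cl2 then C-acylates C7 with the activated ester, with no free ester enolate and no alkoxide present, and gives 18.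

Step 6. Addition at the doubly flanked β-carbon may be slow, so that deprotonation at C9 (γ to the ketone, α to the ester) or loss of facial selectivity takes over. The fallback sets out from 10 and returns at 17. Methylene transfer from dimethylsulfoxonium methylide (Corey–Chaykovsky cyclopropanation, anti to the C5 substituent) should give the cyclopropyl ketone F3. SmI2/HMPA/t-BuOH cleaves the cyclopropane bond that overlaps with the ketyl (C1–CH2), so the CH2 becomes the C10 methyl of the methyl ketone F4. Kinetic enolisation (LiN(iPr)2, Me3SiCl, −78 °C) gives the C2=C7 silyl enol ether F5, which masks the ketone as 11 does. Alkylation with 15 under the conditions of step 10 gives the alkylated silyl enol ether F6, and methanolysis delivers 17.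

Step 12. Hydroxide may add to the C8 carbonyl instead of C2, which reopens ring B and yields a ring X keto acid that cannot be recycled. The fallback sets out from 18 and returns at 19. NaOMe in MeOH at 0 °C performs the retro-Claisen with methoxide: attack at C2 gives the keto dimethyl ester F7, while attack at C8 only regenerates 17, which is returned to step 11. LiOH in THF/H2O then hydrolyses the CH2CO2CH3 ester of F7 selectively (the C3 ester is α-quaternary) to 19.

**Further compounds**

F1 | step 11 | (5R)-2-[(1R,2S)-2-(1-methoxy-2-methyl-1-oxopropan-2-yl)-1-methyl-5-oxocyclohexyl]-5-methyl-5-(triethylsilyloxy)hept-6-enoic acid | O=C1C[C@@](C)(C(CC[C@@](C)(O[Si](CC)(CC)CC)C=C)C(=O)O)[C@@H](C(C)(C)C(=O)OC)CC1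
F2 | step 11 | pentafluorophenyl ester of F1 | O=C1C[C@@](C)(C(CC[C@@](C)(O[Si](CC)(CC)CC)C=C)C(=O)Oc2c(F)c(F)c(F)c(F)c2F)[C@@H](C(C)(C)C(=O)OC)CC1
F3 | step 6 | methyl 2-[6-(2-methoxy-2-oxoethyl)-2-oxobicyclo[4.1.0]heptan-5-yl]-2-methylpropanoate (cyclopropane CH2 anti to the ester-bearing group) | O=C1[C@@H]2C[C@]2(CC(=O)OC)[C@@H](C(C)(C)C(=O)OC)CC1
F4 | step 6 | methyl 2-[(1S,2S)-2-(2-methoxy-2-oxoethyl)-2-methyl-4-oxocyclohexyl]-2-methylpropanoate | O=C1C[C@@](C)(CC(=O)OC)[C@@H](C(C)(C)C(=O)OC)CC1
F5 | step 6 | C2=C7 trimethylsilyl enol ether of F4 | C[Si](C)(C)OC1=CC[C@H](C(C)(C)C(=O)OC)[C@](C)(CC(=O)OC)C1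
F6 | step 6 | C9-alkylated C2=C7 trimethylsilyl enol ether (silyl enol ether of 17) | C[Si](C)(C)OC1=CC[C@H](C(C)(C)C(=O)OC)[C@](C)(C(CC[C@@](C)(O[Si](CC)(CC)CC)C=C)C(=O)OC)C1
F7 | step 12 | methyl 2-{(1R,2S,6S)-6-(1-methoxy-2-methyl-1-oxopropan-2-yl)-1-methyl-2-[(3R)-3-methyl-3-(triethylsilyloxy)pent-4-en-1-yl]-3-oxocyclohexyl}acetate | O=C1CC[C@H](C(C)(C)C(=O)OC)[C@@](C)(CC(=O)OC)[C@@H]1CC[C@@](C)(O[Si](CC)(CC)CC)C=C
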